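**Strategy.** The galloylated lower flavan unit is disconnected at its C2–C3 bond. Its ring C is closed by a redox-neutral hydride-shift cyclization: in nitroalkene 5 the ring A oxygen O1 carries the 3,4-bis(benzyloxy)benzyl group (future C2 and ring B) ortho to a nitrovinyl arm (C4=C3); the hydridic C2–H moves to C4, which is a CH2 in the target, and the resulting oxocarbenium/nitronate pair joins C2 to C3. The step exploits the electron-rich catechol ring B on C2, the aryl ether O1 and the unsubstituted C4. Nef reaction and dynamic-kinetic transfer hydrogenation then set C2 and C3; bromine-directed C4→C6 coupling with an epiafzelechin C4 electrophile and hydrogenolysis finish the synthesis.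

Key step: step 4

Remark: the target is read as (−)-epiafzelechin-(4β→6)-(−)-epicatechin 3-O-gallate (upper unit 2R,3R,4S; lower unit 2R,3R), and (−)-epiafzelechin 14 is taken as a purchasable natural product.

**Route**

Step 1
Reactants: 1 2,4,6-trihydroxybenzaldehyde
Product: 2 2,4-bis(benzyloxy)-6-hydroxybenzaldehyde
Conditions: BnBr (2.1 equiv), K2CO3 (2.2 equiv), DMF, rt
Reagents that add atoms: benzyl bromide, BrCc1ccccc1
Why: Williamson etherification in which the para hydroxyl and one ortho hydroxyl are alkylated while the second ortho hydroxyl, hydrogen-bonded to the aldehyde, should remain free.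

Step 2
Reactants: 2 2,4-bis(benzyloxy)-6-hydroxybenzaldehyde; 3 3,4-bis(benzyloxy)benzyl chloride
Product: 4 2,4-bis(benzyloxy)-6-{[3,4-bis(benzyloxy)benzyl]oxy}benzaldehyde
Conditions: K2CO3, KI (cat.), DMF, 60 °C
Reagents that add atoms: none
Why: Williamson etherification of the chelated phenol under more forcing, iodide-catalysed conditions places the future C2 and ring B on O1.

Step 3
Reactants: 4 2,4-bis(benzyloxy)-6-{[3,4-bis(benzyloxy)benzyl]oxy}benzaldehyde
Product: 5 (E)-1,5-bis(benzyloxy)-3-{[3,4-bis(benzyloxy)benzyl]oxy}-2-(2-nitrovinyl)benzene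
Conditions: CH3NO2 (solvent), NH4OAc, 90 °C
Reagents that add atoms: nitromethane, C[N+](=O)[O-]
Why: Henry (nitroaldol) condensation with dehydration should give the thermodynamically preferred E-nitrostyrene, as is usual for 2,4,6-trialkoxybenzaldehydes.

Step 4
Reactants: 5 (E)-1,5-bis(benzyloxy)-3-{[3,4-bis(benzyloxy)benzyl]oxy}-2-(2-nitrovinyl)benzene
Product: 7 rac-5,7-bis(benzyloxy)-2-[3,4-bis(benzyloxy)phenyl]-3-nitrochroman (mixture of 2,3-trans and 2,3-cis isomers), via oxocarbenium nitronate zwitterion 6 (not isolated)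
Conditions: Sc(OTf)3 (10 mol %), ClCH2CH2Cl, 60 °C
Reagents that add atoms: none
Why: Sc(OTf)3 binds the nitro group, the C2–H of the 3,4-bis(benzyloxy)benzyl ether shifts as hydride to C4 through a six-membered [1,5] transition state, and the O1=C2 oxocarbenium/C3 nitronate zwitterion 6 collapses by attack of C3 on C2. This is a hydride-transfer-initiated cyclization (internal redox, the ether counterpart of the tert-amino effect), known for ortho-benzyloxy benzylidene malonates and barbiturates that close to 2-arylchromans in the same way; here a nitroalkene serves as the acceptor. Ring C closes in a 6-endo-trig mode at the oxocarbenium (enolexo with respect to the nitronate). C2 and C3 are formed without absolute control and a chair-like closure should favour the 2,3-trans isomer, but neither centre needs control here because C3 becomes a carbonyl in step 5 and C2 is equilibrated and fixed in step 6. The step needs the hydride to leave the O1 benzyl group and not the O5 benzyl group, which is also ortho to the nitrovinyl arm; the two alkoxy groups of the future ring B make its C–H far more hydridic and its oxocarbenium far more stabilised, and the O7 benzyl group cannot reach C4. Twisting of the 2,6-disubstituted nitrovinyl group out of the plane of ring A offsets the donor effect of the three alkoxy groups and holds C4 next to the O–CH2 hydrogens.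

Step 5
Reactants: 7 rac-5,7-bis(benzyloxy)-2-[3,4-bis(benzyloxy)phenyl]-3-nitrochroman
Product: 9 rac-5,7-bis(benzyloxy)-2-[3,4-bis(benzyloxy)phenyl]chroman-3-one, via potassium nitronate 8 (not isolated)
Conditions: KOt-Bu, THF, −78 °C; then aq. TiCl3, NH4OAc, THF/H2O, 0 °C to rt
Reagents that add atoms: water, O
Why: Nef reaction in its reductive variant, in which the nitronate is reduced by trivalent titanium to the imine and this hydrolyses to the ketone, so that the C2 and C3 configurations of 7 do not matter.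

Step 6
Reactants: 9 rac-5,7-bis(benzyloxy)-2-[3,4-bis(benzyloxy)phenyl]chroman-3-one
Product: 10 (2R,3R)-5,7-bis(benzyloxy)-2-[3,4-bis(benzyloxy)phenyl]chroman-3-ol (5,7,3',4'-tetra-O-benzyl-(−)-epicatechin)
Conditions: RuCl[(R,R)-TsDPEN](mesitylene) (2 mol %), HCO2H/Et3N 5:2, CH2Cl2, 30 °C
Reagents that add atoms: none
Why: Noyori–Ikariya asymmetric transfer hydrogenation with dynamic kinetic resolution, in which C2 of 9 epimerises through the enol in the amine medium, the catalyst should reduce the 2R ketone faster and deliver hydride anti to the C2 aryl group, setting 2R and 3R (2,3-cis) together; the ligand antipode is chosen on the aryl-side model, the sense is to be confirmed against 10 made by benzylation of natural (−)-epicatechin, and the (S,S) complex is used if it is opposite.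

Step 7
Reactants: 10 5,7,3',4'-tetra-O-benzyl-(−)-epicatechin
Product: 11 (2R,3R)-8-bromo-5,7-bis(benzyloxy)-2-[3,4-bis(benzyloxy)phenyl]chroman-3-ol
Conditions: NBS (1.0 equiv), CH2Cl2, −20 °C
Reagents that add atoms: N-bromosuccinimide, BrN1C(=O)CCC1=O
Why: Electrophilic aromatic bromination, in which C8 of a 5,7-dialkoxyflavan is the more reactive and less hindered position, so that one equivalent of NBS should brominate there and block it.

Step 8
Reactants: 11 (2R,3R)-8-bromo-5,7-bis(benzyloxy)-2-[3,4-bis(benzyloxy)phenyl]chroman-3-ol; 12 3,4,5-tris(benzyloxy)benzoic acid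
Product: 13 8-bromo-5,7,3',4'-tetra-O-benzyl-(−)-epicatechin 3-O-[3,4,5-tris(benzyloxy)benzoate]
Conditions: DCC, DMAP (cat.), CH2Cl2, rt
Reagents that add atoms: none
Why: Steglich esterification of the axial C3 hydroxyl, which touches no stereocentre.

Step 9
Reactants: 14 (−)-epiafzelechin
Product: 15 (2R,3R)-5,7-bis(benzyloxy)-2-[4-(benzyloxy)phenyl]chroman-3-ol (5,7,4'-tri-O-benzyl-(−)-epiafzelechin)
Conditions: BnBr (3.2 equiv), K2CO3, DMF, 0 °C to rt
Reagents that add atoms: benzyl bromide, BrCc1ccccc1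
Why: Williamson etherification of the three phenols, which are far more acidic than the C3 alcohol, with low temperature limiting C-benzylation and C2 epimerisation.

Step 10
Reactants: 15 5,7,4'-tri-O-benzyl-(−)-epiafzelechin
Product: 16 (2R,3R,4S)-5,7-bis(benzyloxy)-2-[4-(benzyloxy)phenyl]-4-(2-ethoxyethoxy)chroman-3-ol (4β ether)
Conditions: DDQ (2 equiv), 2-ethoxyethanol, CH2Cl2, rt
Reagents that add atoms: 2-ethoxyethanol, CCOCCO
Why: DDQ oxidation of the benzylic C4 position activated by ring A gives a quinone-methide-like cation that the alcohol should trap trans to the C3 hydroxyl (4β), as in the epicatechin series.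

Step 11
Reactants: 16 (2R,3R,4S)-5,7-bis(benzyloxy)-2-[4-(benzyloxy)phenyl]-4-(2-ethoxyethoxy)chroman-3-ol
Product: 17 (2R,3R,4S)-6,8-dibromo-5,7-bis(benzyloxy)-2-[4-(benzyloxy)phenyl]-4-(2-ethoxyethoxy)chroman-3-ol
Conditions: NBS (2.2 equiv), CH2Cl2, 0 °C to rt
Reagents that add atoms: N-bromosuccinimide, BrN1C(=O)CCC1=O
Why: Electrophilic aromatic bromination at C8 and C6 caps both nucleophilic positions of ring A of the electrophile so that it cannot condense with itself.

Step 12
Reactants: 13 8-bromo-5,7,3',4'-tetra-O-benzyl-(−)-epicatechin 3-O-[3,4,5-tris(benzyloxy)benzoate] (1.5 equiv); 17 (2R,3R,4S)-6,8-dibromo-5,7-bis(benzyloxy)-2-[4-(benzyloxy)phenyl]-4-(2-ethoxyethoxy)chroman-3-ol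
Product: 18 6,8-dibromo-5,7,4'-tri-O-benzyl-(−)-epiafzelechin-(4β→6)-8-bromo-5,7,3',4'-tetra-O-benzyl-(−)-epicatechin 3-O-[3,4,5-tris(benzyloxy)benzoate]
Conditions: TMSOTf (0.3 equiv), CH2Cl2, −78 to −20 °C
Reagents that add atoms: none
Why: Lewis acid ionisation of the C4 ether gives the C4 benzylic cation, which should undergo Friedel–Crafts alkylation at C6 of 13 (C8 being blocked by bromine) from the face anti to the C3 hydroxyl, giving the 3,4-trans 4β→6 interflavan bond.

Step 13
Reactants: 18 protected tribromo dimer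
Product: 19 (−)-epiafzelechin-(4β→6)-(−)-epicatechin 3-O-gallate
Conditions: H2 (1 atm), Pd(OH)2/C, NaOAc, THF/MeOH/H2O, rt
Reagents that add atoms: none
Why: Catalytic hydrogenolysis should remove the ten benzyl ethers and the three aryl bromides in one operation, with acetate buffering the HBr that would otherwise cleave the acid-labile interflavan bond.

**Compound list**

1 | 2,4,6-trihydroxybenzaldehyde | O=Cc1c(O)cc(O)cc1O | starting material
2 | 2,4-bis(benzyloxy)-6-hydroxybenzaldehyde | O=Cc1c(O)cc(OCc2ccccc2)cc1OCc1ccccc1 | intermediate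
3 | 3,4-bis(benzyloxy)benzyl chloride | ClCc1ccc(OCc2ccccc2)c(OCc2ccccc2)c1 | starting material
4 | 2,4-bis(benzyloxy)-6-{[3,4-bis(benzyloxy)benzyl]oxy}benzaldehyde | O=Cc1c(OCc2ccc(OCc3ccccc3)c(OCc3ccccc3)c2)cc(OCc2ccccc2)cc1OCc1ccccc1 | intermediate
5 | (E)-1,5-bis(benzyloxy)-3-{[3,4-bis(benzyloxy)benzyl]oxy}-2-(2-nitrovinyl)benzene | [O-][N+](=O)/C=C/c1c(OCc2ccc(OCc3ccccc3)c(OCc3ccccc3)c2)cc(OCc2ccccc2)cc1OCc1ccccc1 | intermediate
6 | zwitterion after hydride shift: aryl(3,4-bis(benzyloxy)benzylidene)oxonium bearing a 2-(aci-nitro)ethyl nitronate arm | [O-][N+]([O-])=CCc1c(OCc2ccccc2)cc(OCc2ccccc2)cc1[O+]=Cc1ccc(OCc2ccccc2)c(OCc2ccccc2)c1 | intermediate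
7 | rac-5,7-bis(benzyloxy)-2-[3,4-bis(benzyloxy)phenyl]-3-nitrochroman, mixture of 2,3-trans and 2,3-cis | [O-][N+](=O)C1Cc2c(OCc3ccccc3)cc(OCc3ccccc3)cc2OC1c1ccc(OCc2ccccc2)c(OCc2ccccc2)c1 | intermediate
8 | potassium nitronate of 7 | [K+].[O-][N+]([O-])=C1Cc2c(OCc3ccccc3)cc(OCc3ccccc3)cc2OC1c1ccc(OCc2ccccc2)c(OCc2ccccc2)c1 | intermediate
9 | rac-5,7-bis(benzyloxy)-2-[3,4-bis(benzyloxy)phenyl]chroman-3-one | O=C1Cc2c(OCc3ccccc3)cc(OCc3ccccc3)cc2OC1c1ccc(OCc2ccccc2)c(OCc2ccccc2)c1 | intermediate
10 | (2R,3R)-5,7-bis(benzyloxy)-2-[3,4-bis(benzyloxy)phenyl]chroman-3-ol (tetra-O-benzyl-(−)-epicatechin, 2,3-cis) | O[C@@H]1Cc2c(OCc3ccccc3)cc(OCc3ccccc3)cc2O[C@@H]1c1ccc(OCc2ccccc2)c(OCc2ccccc2)c1 | intermediate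
11 | (2R,3R)-8-bromo-5,7-bis(benzyloxy)-2-[3,4-bis(benzyloxy)phenyl]chroman-3-ol | O[C@@H]1Cc2c(OCc3ccccc3)cc(OCc3ccccc3)c(Br)c2O[C@@H]1c1ccc(OCc2ccccc2)c(OCc2ccccc2)c1 | intermediate
12 | 3,4,5-tris(benzyloxy)benzoic acid | OC(=O)c1cc(OCc2ccccc2)c(OCc2ccccc2)c(OCc2ccccc2)c1 | starting material
13 | 8-bromo-5,7,3',4'-tetra-O-benzyl-(−)-epicatechin 3-O-[3,4,5-tris(benzyloxy)benzoate] (2R,3R) | O=C(O[C@@H]1Cc2c(OCc3ccccc3)cc(OCc3ccccc3)c(Br)c2O[C@@H]1c1ccc(OCc2ccccc2)c(OCc2ccccc2)c1)c1cc(OCc2ccccc2)c(OCc2ccccc2)c(OCc2ccccc2)c1 | intermediate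
14 | (−)-epiafzelechin, (2R,3R)-2-(4-hydroxyphenyl)chroman-3,5,7-triol | O[C@@H]1Cc2c(O)cc(O)cc2O[C@@H]1c1ccc(O)cc1 | starting material
15 | (2R,3R)-5,7-bis(benzyloxy)-2-[4-(benzyloxy)phenyl]chroman-3-ol | O[C@@H]1Cc2c(OCc3ccccc3)cc(OCc3ccccc3)cc2O[C@@H]1c1ccc(OCc2ccccc2)cc1 | intermediate
16 | (2R,3R,4S)-5,7-bis(benzyloxy)-2-[4-(benzyloxy)phenyl]-4-(2-ethoxyethoxy)chroman-3-ol (2,3-cis, 3,4-trans, 4β ether) | CCOCCO[C@H]1c2c(OCc3ccccc3)cc(OCc3ccccc3)cc2O[C@H](c2ccc(OCc3ccccc3)cc2)[C@@H]1O | intermediate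
17 | (2R,3R,4S)-6,8-dibromo-5,7-bis(benzyloxy)-2-[4-(benzyloxy)phenyl]-4-(2-ethoxyethoxy)chroman-3-ol | CCOCCO[C@H]1c2c(OCc3ccccc3)c(Br)c(OCc3ccccc3)c(Br)c2O[C@H](c2ccc(OCc3ccccc3)cc2)[C@@H]1O | intermediate
18 | protected dimer: 6,8-dibromo-tri-O-benzyl-epiafzelechin unit joined by its C4 (β) to C6 of the 8-bromo-tetra-O-benzyl-epicatechin 3-O-tris(benzyloxy)benzoate unit | O=C(O[C@@H]1Cc2c(c(Br)c(OCc3ccccc3)c([C@H]3c4c(OCc5ccccc5)c(Br)c(OCc5ccccc5)c(Br)c4O[C@H](c4ccc(OCc5ccccc5)cc4)[C@@H]3O)c2OCc2ccccc2)O[C@@H]1c1ccc(OCc2ccccc2)c(OCc2ccccc2)c1)c1cc(OCc2ccccc2)c(OCc2ccccc2)c(OCc2ccccc2)c1 | intermediate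
19 | (−)-epiafzelechin-(4β→6)-(−)-epicatechin 3-O-gallate | O=C(O[C@@H]1Cc2c(cc(O)c([C@H]3c4c(O)cc(O)cc4O[C@H](c4ccc(O)cc4)[C@@H]3O)c2O)O[C@@H]1c1ccc(O)c(O)c1)c1cc(O)c(O)c(O)c1 | target

**Totals and risks**

Total step count: 13. Longest linear sequence: 10 steps (steps 1 to 8, then 12 and 13).

Steps most likely to fail:

Step 4 (key step). The hydride transfer may be too slow because the three alkoxy groups of ring A deactivate the nitroalkene, or the Lewis acid may ionise the electron-rich benzylic C–O bond before the C–H bond reacts. The fallback sets out from 5. Conjugate reduction (NaBH4, THF/MeOH, 0 °C) should give the nitroalkane 1,5-bis(benzyloxy)-3-{[3,4-bis(benzyloxy)benzyl]oxy}-2-(2-nitroethyl)benzene F1. Oxidative C–H cleavage of its 3,4-bis(benzyloxy)benzyl ether with DDQ (LiClO4, 2,6-dichloropyridine, ClCH2CH2Cl, rt) would then generate the same O1=C2 oxocarbenium with an external oxidant, and the nitronate carbon would close the C2–C3 bond (cross-dehydrogenative coupling of an electron-rich benzyl ether with a nitroalkane). The fallback comes back to the route at 7.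

Step 12. Friedel–Crafts attack by the hindered, bromine-deactivated C6 position may be slower than diversion of the C4 cation into elimination or O-alkylation by the free C3 hydroxyl. The fallback sets out from 17 and changes the activation from hard Lewis acid ionisation to soft thiophilic activation. Exchange of the C4 ether with benzyl mercaptan (BnSH, BF3·OEt2, CH2Cl2, −40 °C) should give the 4β-thioether (2R,3S,4S)-4-(benzylthio)-6,8-dibromo-5,7-bis(benzyloxy)-2-[4-(benzyloxy)phenyl]chroman-3-ol F4. Treatment of F4 with AgBF4 in THF at 0 °C in the presence of 13 would release the C4 cation under nearly neutral conditions. The fallback comes back to the route at 18.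

Step 6. Enantiomer discrimination may be poor if C2 epimerisation is slow relative to reduction, or facial selectivity may be low for this non-conjugated ketone. The fallback sets out from 9 and replaces catalyst control by substrate control plus resolution. Reduction with LiBH(s-Bu)3 (THF, −78 °C) should deliver hydride anti to the C2 aryl group and give the racemic cis alcohol rac-(2R*,3R*)-5,7-bis(benzyloxy)-2-[3,4-bis(benzyloxy)phenyl]chroman-3-ol F2. Acylation with (1S)-camphanic chloride (DMAP, pyridine, CH2Cl2) and separation of the diastereomeric esters by chromatography or crystallisation would give the (2R,3R) camphanate F3. Saponification (LiOH, THF/H2O) would remove the auxiliary, and the fallback comes back to the route at 10.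

**Further compounds**

F1 | step 4 | 1,5-bis(benzyloxy)-3-{[3,4-bis(benzyloxy)benzyl]oxy}-2-(2-nitroethyl)benzene | [O-][N+](=O)CCc1c(OCc2ccc(OCc3ccccc3)c(OCc3ccccc3)c2)cc(OCc2ccccc2)cc1OCc1ccccc1
F2 | step 6 | rac-(2R*,3R*)-5,7-bis(benzyloxy)-2-[3,4-bis(benzyloxy)phenyl]chroman-3-ol (both enantiomers) | O[C@@H]1Cc2c(OCc3ccccc3)cc(OCc3ccccc3)cc2O[C@@H]1c1ccc(OCc2ccccc2)c(OCc2ccccc2)c1.O[C@H]1Cc2c(OCc3ccccc3)cc(OCc3ccccc3)cc2O[C@H]1c1ccc(OCc2ccccc2)c(OCc2ccccc2)c1
F3 | step 6 | (2R,3R)-5,7-bis(benzyloxy)-2-[3,4-bis(benzyloxy)phenyl]chroman-3-yl (1S)-camphanate | O=C(O[C@@H]1Cc2c(OCc3ccccc3)cc(OCc3ccccc3)cc2O[C@@H]1c1ccc(OCc2ccccc2)c(OCc2ccccc2)c1)[C@@]12CC[C@@](C)(C(=O)O1)C2(C)C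
F4 | step 12 | (2R,3S,4S)-4-(benzylthio)-6,8-dibromo-5,7-bis(benzyloxy)-2-[4-(benzyloxy)phenyl]chroman-3-ol | c1ccccc1CS[C@H]1c2c(OCc3ccccc3)c(Br)c(OCc3ccccc3)c(Br)c2O[C@H](c2ccc(OCc3ccccc3)cc2)[C@@H]1O
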